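## Retrosynthetic overview

1. Enabling feature (gibberellane numbering): in the bicyclo[3.2.1]octane of rings C and D, quaternary C8 is bonded to C14, which is β to the C12 carbinol carbon, and to C15–C16(=C17), while C13 joins C14 and C16. With C12 as a ketone and C16=C17 as an alkyne, a C8 radical closes ring C at C8–C14 (vinyl ketone C12(=O)–C13=C14 hung on C9) and ring D at C13–C16 (propargyl arm on C8) in one cascade.
2. The C8 radical comes from a tertiary alcohol (N-phthalimidoyl oxalate), made by propargylation of the C8 ketone of a ring B β-keto ester; ring B comes from a Dieckmann closure C6–C8.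
3. The C9–C10 bond and the 19,10-lactone come from an ester enolate aldol/lactonization on a ring A enedione; ring A comes from the quinone monoketal of methyl 5-methoxysalicylate (asymmetric Mukaiyama–Michael at C5, methylation at C4).
4. The ring A enone C1=C2–C3=O is carried as the latent 1β-hydroxy-3-ketone (late epoxidation and reductive opening); the C12 ketone left by the cascade becomes the 12α-alcohol.
5. Ring order: A (from the arene) → lactone → B → C and D together → adjustments at C12, C1 and C7.

Key step: step 15

Remark 1: α is the face of rings A and B that carries the lactone bridge, β the opposite face; ring A = C1–C5, C10; ring B = C5, C6, C8, C9, C10; ring C = C8, C9, C11–C14; ring D = C8, C13–C16.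
Remark 2 (assumption): the (S,S)-ligand in step 3 is taken to give the (R) configuration at C5; if the sense of induction is the opposite, the (R,R)-ligand is used.
Remark 3: ester 11 is racemic, so 13 to 20 are mixtures at C12, and 19 to 23 are mixtures at the C8 carbinol carbon; both centers are erased later (steps 13 and 15) and are left undefined in the SMILES.

## Route

Step 1
Reactants: 1 methyl 5-methoxysalicylate
Product: 2 methyl 3,3-dimethoxy-6-oxocyclohexa-1,4-diene-1-carboxylate
Conditions: PhI(OAc)2, MeOH, 0 °C
Reagents that add atoms: methanol (CO)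
Why: Oxidative dearomatization of a para-methoxyphenol by a hypervalent iodine reagent in methanol traps the phenoxonium ion at the future C10 as the dimethyl ketal (quinone monoketal formation); no stereocenter is made.

Step 2
Reactants: 3 tert-butyl acetate
Product: 5 1-tert-butoxy-1-(trimethylsilyloxy)ethene, via lithium enolate of tert-butyl acetate 4 (not isolated)
Conditions: LiN(i-Pr)2, THF, –78 °C; TMSCl, –78 °C → rt
Reagents that add atoms: chlorotrimethylsilane (C[Si](C)(C)Cl)
Why: Kinetic deprotonation of the ester and O-silylation give the silyl ketene acetal needed for the Mukaiyama–Michael reaction.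

Step 3
Reactants: 2 quinone monoketal ester; 5 silyl ketene acetal
Product: 6 methyl (6R)-6-(2-tert-butoxy-2-oxoethyl)-5,5-dimethoxy-2-oxocyclohex-3-ene-1-carboxylate (C1 epimers and enol form; the side chain sits on the future C5)
Conditions: Cu(SbF6)2 (10 mol%), (S,S)-t-Bu-box (11 mol%), (CF3)2CHOH (1.2 equiv), CH2Cl2/PhMe, –78 °C
Reagents that add atoms: none
Why: Catalytic asymmetric Mukaiyama–Michael addition: the 2-alkoxycarbonyl enone binds divalent copper as a bidentate chelate, only the doubly activated C4=C5 bond reacts, and the C2-symmetric bis(oxazoline) ligand shields one face so that the acetate unit should enter at C5 with (R) configuration, the silyl group passing to hexafluoroisopropanol.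

Step 4
Reactants: 6 Michael adduct
Product: 7 methyl (1S,6R)-6-(2-tert-butoxy-2-oxoethyl)-5,5-dimethoxy-1-methyl-2-oxocyclohex-3-ene-1-carboxylate
Conditions: MeI, Cs2CO3, acetone, 0 °C → rt
Reagents that add atoms: iodomethane (CI)
Why: C-Alkylation of the cyclic β-keto ester enolate takes place anti to the neighboring C5 side chain, which should set quaternary C4 with the methyl trans and the C19 ester cis to the side chain.

Step 5
Reactants: 7 quaternary keto ester ketal
Product: 8 methyl (1S,6R)-6-(2-tert-butoxy-2-oxoethyl)-1-methyl-2,5-dioxocyclohex-3-ene-1-carboxylate (ring A enedione)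
Conditions: TsOH·H2O (cat.), acetone/H2O, rt
Reagents that add atoms: water (O)
Why: Acid hydrolysis of the allylic dimethyl ketal frees the C10 ketone; aromatization is impossible because C4 is quaternary, and the tert-butyl ester tolerates dilute acid.

Step 6
Reactants: 9 methyl 4-oxobutanoate
Product: 10 methyl 4-hydroxyhex-5-enoate (racemic)
Conditions: CH2=CHMgBr, THF, –78 °C; sat. aq. NH4Cl, used crude
Reagents that add atoms: vinylmagnesium bromide (C=C[Mg]Br)
Why: Grignard addition is chemoselective for the aldehyde over the methyl ester at low temperature; the carbinol carbon (future C12) is racemic and is erased in step 13.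

Step 7
Reactants: 10 hydroxy ester
Product: 11 methyl 4-[(tert-butyldimethylsilyl)oxy]hex-5-enoate (racemic)
Conditions: TBSCl, imidazole, DMF, 0 °C → rt
Reagents that add atoms: tert-butyldimethylsilyl chloride (CC(C)(C)[Si](C)(C)Cl)
Why: Standard silylation blocks lactonization of the γ-hydroxy ester and masks the future C12 ketone.

Step 8
Reactants: 8 ring A enedione; 11 silyloxy ester
Product: 14 ring A enone lactone diester (3-oxo-1-ene; 4β-methyl; C19–O–C10 γ-lactone on the α-face; 5β-H; α-CH2CO2t-Bu on C5; β-CH(CO2Me)CH2CH(OTBS)CH=CH2 on C10 with C9 as in the target), via lithium E(O)-enolate of the silyloxy ester 12 (not isolated), via lithium C10 aldolate 13 (not isolated)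
Conditions: 11, LiN(i-Pr)2, THF, –78 °C; then 8, –78 → 0 °C; sat. aq. NH4Cl
Reagents that add atoms: none
Why: Aldol addition then lactonization: the E(O) lithium enolate adds 1,2 to the less hindered C10 carbonyl from the face anti to the pseudoaxial C19 ester (sets C10), a Zimmerman–Traxler chair with C5 equatorial gives the anti aldol (sets C9 so that C11 will be cis to O10 in ring B), and the axial C10 alkoxide closes the γ-lactone on the syn-axial C19 methyl ester, which the tert-butyl ester cannot do.

Step 9
Reactants: 14 ring A enone lactone diester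
Product: 17 tricyclic β-keto ester (rings A and B with the 19,10-lactone; 8-oxo; 6β-CO2t-Bu; 9β-H; 9α-CH2CH(OTBS)CH=CH2), via lithium enolate of the tert-butyl ester 15 (not isolated), via lithium enolate of the β-keto ester 16 (not isolated)
Conditions: LiN(SiMe3)2 (2.2 equiv), THF, –78 → –30 °C; AcOH at –78 °C
Reagents that add atoms: none
Why: Dieckmann condensation: the base should remove a proton from the unhindered C6 methylene and not from the hindered C9 methine, the ester enolate acylates the C8 methyl ester (5-exo-trig) to close ring B trans to ring A, the product is protected as its enolate, and C6 settles with the ester trans to C4 (β).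

Step 10
Reactants: 17 tricyclic β-keto tert-butyl ester
Product: 18 tricyclic β-keto allyl ester (as 17 with 6β-CO2CH2CH=CH2)
Conditions: allyl alcohol (10 equiv), PhMe, 110 °C
Reagents that add atoms: allyl alcohol (C=CCO)
Why: β-Keto tert-butyl esters lose tert-butanol on heating to give an acylketene that is trapped by allyl alcohol (thermal transesterification), which brings in an ester removable at the end under neutral conditions without base touching the β-acyloxy ketone.

Step 11
Reactants: 18 tricyclic β-keto allyl ester
Product: 19 tertiary homopropargylic alcohol (as 18 with C8(OH)(CH2C≡CH); both C8 epimers)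
Conditions: In powder, propargyl bromide, THF/H2O (1:1), rt
Reagents that add atoms: propargyl bromide (C#CCBr)
Why: Barbier propargylation in water: the allenylindium reagent adds (SE2') to the reactive C8 ketone without enolizing the β-keto ester and leaves the hindered conjugated C3 ketone alone; the configuration of the new carbinol carbon does not matter because it becomes a planar radical.

Step 12
Reactants: 19 silyl ether
Product: 20 diol (as 19 with 9α-CH2CH(OH)CH=CH2)
Conditions: HF·pyridine, THF, 0 °C → rt
Reagents that add atoms: none
Why: Fluoride-mediated cleavage of the silyl ether; the lactone and the esters are inert.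

Step 13
Reactants: 20 diol
Product: 21 vinyl ketone tertiary alcohol (9α-CH2C(=O)CH=CH2; C8(OH)(CH2C≡CH))
Conditions: Dess–Martin periodinane, NaHCO3, CH2Cl2, 0 °C
Reagents that add atoms: none
Why: Dess–Martin oxidation converts the secondary allylic alcohol to the vinyl ketone while the tertiary alcohol cannot be oxidized, and it removes the C12 epimer mixture.

Step 14
Reactants: 21 vinyl ketone tertiary alcohol
Product: 23 tert-alkyl N-phthalimidoyl oxalate (C8–O–CO–CO–O–N-phthalimide; rest as in the vinyl ketone), via tert-alkyl chlorooxalate 22 (not isolated)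
Conditions: (COCl)2 (5 equiv), CH2Cl2, 0 °C → rt, then evaporation; N-hydroxyphthalimide, Et3N, THF, 0 °C; used without chromatography
Reagents that add atoms: oxalyl chloride (O=C(Cl)C(=O)Cl); N-hydroxyphthalimide (O=C1c2ccccc2C(=O)N1O)
Why: Acylation of the tertiary alcohol by excess oxalyl chloride and esterification of the chlorooxalate with N-hydroxyphthalimide give the redox-active tert-alkyl N-phthalimidoyl oxalate, a known activation of tertiary alcohols as radical precursors; the γ-hydroxy enone should stay open-chain because the ketone is conjugated.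

Step 15
Reactants: 23 tert-alkyl N-phthalimidoyl oxalate
Product: 24 allyl ester of the 3,12-dioxo-1,16-diene 19,10-lactone (rings A to D complete; 5β-H; 6β-CO2allyl; 9β-H; C8 and C13 as in the target)
Conditions: Ru(bpy)3(PF6)2 (2 mol%), Hantzsch ester (1.5 equiv, slow addition), i-Pr2NEt·HBF4 (1 equiv), degassed THF/CH2Cl2 (0.005 M), blue LEDs, rt
Reagents that add atoms: none
Why: Proposed new method: single-electron reduction of the N-phthalimidoyl oxalate by the photogenerated monovalent ruthenium complex expels phthalimide anion and two CO2 to leave the planar tertiary C8 radical, which adds to C14, the β-carbon of the C9-tethered vinyl ketone, to give the α-keto radical at C13, which in turn adds to C16 of the propargyl arm; the C17 vinyl radical then takes a hydrogen atom from the Hantzsch ester to give the exocyclic methylene. The closest known reactions are the photoredox fragmentation of tert-alkyl N-phthalimidoyl oxalates with Giese trapping by enones, and tin- or manganese-mediated tandem radical cyclizations that end on an alkyne; their merger in one cascade started from an oxalate has not been shown. Ring C closes 6-endo-trig (C8 to C14) and ring D closes 5-exo-dig (C13 to C16), which builds the bicyclo[3.2.1]octane. C8 is set by the existing C9 stereocenter, because the three-atom tether on the α-face of ring B can reach only the α-face of the C8 radical (cis 6-5 fusion), which leaves the propargyl arm β; C13 follows from C8, since the arm can bridge only on the face it occupies. The step needs 6-endo over 5-exo regioselectivity, secured by the polarity match of the nucleophilic tertiary radical with the enone β-carbon and by the carbonyl lying inside the forming ring, and it needs closure of the C13 radical to outrun hydrogen transfer, secured by high dilution and slow addition of the Hantzsch ester. Both C8 carbinol epimers converge because the radical is planar.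

Step 16
Reactants: 24 pentacyclic enone ketone
Product: 25 12α-alcohol (as 24 with 12-OH axial and anti to the C15–C16 bridge)
Conditions: NaBH4, MeOH/CH2Cl2 (1:1), –78 °C
Reagents that add atoms: none
Why: Borohydride at low temperature reduces the saturated C12 ketone faster than the conjugated and α-quaternary C3 ketone, and because the axial approach on the α-face is closed by the syn-axial C9–C10 bond the hydride should enter from the side of the C15–C16 bridge and leave the hydroxyl axial (12α).

Step 17
Reactants: 25 12α-alcohol
Product: 26 1β,2β-epoxy-3-ketone (as 25 with the ring A enone epoxidized on the β-face)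
Conditions: t-BuOOH (decane), DBU, CH2Cl2, 0 °C → rt
Reagents that add atoms: tert-butyl hydroperoxide (CC(C)(C)OO)
Why: Nucleophilic (Weitz–Scheffer) epoxidation: the hydroperoxide anion adds to C1 axially on the β-face, anti to the C10–O bond and away from the lactone bridge that covers the α-face, and ring closure gives the 1β,2β-epoxide.

Step 18
Reactants: 26 epoxy ketone
Product: 27 allyl ester of the target (1β-OH; 12α-OH; 3-oxo)
Conditions: SmI2 (2.5 equiv), THF/MeOH, –78 °C
Reagents that add atoms: none
Why: Divalent samarium reduces the α,β-epoxy ketone by cleavage of the C2–O bond next to the carbonyl and gives the β-hydroxy ketone with the C1 oxygen untouched (1β-OH); no carbanion is formed at C1, so the C10–O lactone bond is not eliminated.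

Step 19
Reactants: 27 allyl ester of the target
Product: 28 CNP0259985.1 (1β,12α-dihydroxy-3-oxo 19,10-lactone 7-acid)
Conditions: Pd(PPh3)4 (5 mol%), morpholine (5 equiv), THF, rt
Reagents that add atoms: none
Why: Allyl transfer from the ester to morpholine through a π-allyl complex of zerovalent palladium (Tsuji–Trost type) frees the C7 acid under neutral conditions that spare the β-hydroxy ketone, the lactone and the exocyclic alkene.

## Compound list

1 | methyl 5-methoxysalicylate | COC(=O)c1cc(OC)ccc1O | starting material
2 | methyl 3,3-dimethoxy-6-oxocyclohexa-1,4-diene-1-carboxylate | COC(=O)C1=CC(OC)(OC)C=CC1=O | intermediate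
3 | tert-butyl acetate | CC(=O)OC(C)(C)C | starting material
4 | lithium enolate of tert-butyl acetate (not isolated) | C=C(O[Li])OC(C)(C)C | intermediate
5 | 1-tert-butoxy-1-(trimethylsilyloxy)ethene | C=C(O[Si](C)(C)C)OC(C)(C)C | intermediate
6 | methyl (6R)-6-(2-tert-butoxy-2-oxoethyl)-5,5-dimethoxy-2-oxocyclohex-3-ene-1-carboxylate | O=C1C=CC(OC)(OC)[C@H](CC(=O)OC(C)(C)C)C1C(=O)OC | intermediate
7 | methyl (1S,6R)-6-(2-tert-butoxy-2-oxoethyl)-5,5-dimethoxy-1-methyl-2-oxocyclohex-3-ene-1-carboxylate | O=C1C=CC(OC)(OC)[C@H](CC(=O)OC(C)(C)C)[C@]1(C)C(=O)OC | intermediate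
8 | methyl (1S,6R)-6-(2-tert-butoxy-2-oxoethyl)-1-methyl-2,5-dioxocyclohex-3-ene-1-carboxylate | O=C1C=CC(=O)[C@H](CC(=O)OC(C)(C)C)[C@]1(C)C(=O)OC | intermediate
9 | methyl 4-oxobutanoate | COC(=O)CCC=O | starting material
10 | methyl 4-hydroxyhex-5-enoate (racemic) | COC(=O)CCC(O)C=C | intermediate
11 | methyl 4-[(tert-butyldimethylsilyl)oxy]hex-5-enoate (racemic) | COC(=O)CCC(O[Si](C)(C)C(C)(C)C)C=C | intermediate
12 | lithium E(O)-enolate of the silyloxy ester (not isolated) | CO/C(O[Li])=C\CC(O[Si](C)(C)C(C)(C)C)C=C | intermediate
13 | lithium C10 aldolate (not isolated) | O=C1C=C[C@@](O[Li])([C@@H](C(=O)OC)CC(O[Si](C)(C)C(C)(C)C)C=C)[C@H](CC(=O)OC(C)(C)C)[C@]1(C)C(=O)OC | intermediate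
14 | ring A enone 19,10-lactone with CH2CO2t-Bu on C5 and the C9 ester chain on C10 | O=C1C=C[C@@]2(OC(=O)[C@@]1(C)[C@H]2CC(=O)OC(C)(C)C)[C@@H](C(=O)OC)CC(O[Si](C)(C)C(C)(C)C)C=C | intermediate
15 | lithium enolate of the tert-butyl ester at C6 (not isolated) | O=C1C=C[C@@]2(OC(=O)[C@@]1(C)[C@H]2C=C(O[Li])OC(C)(C)C)[C@@H](C(=O)OC)CC(O[Si](C)(C)C(C)(C)C)C=C | intermediate
16 | lithium enolate of the ring B β-keto ester (not isolated) | O=C1C=C[C@]23OC(=O)[C@@]1(C)[C@H]2C(C(=O)OC(C)(C)C)=C(O[Li])[C@H]3CC(O[Si](C)(C)C(C)(C)C)C=C | intermediate
17 | tricyclic β-keto tert-butyl ester (8-oxo; 6β-CO2t-Bu; 9α-CH2CH(OTBS)CH=CH2) | O=C1C=C[C@]23OC(=O)[C@@]1(C)[C@H]2[C@H](C(=O)OC(C)(C)C)C(=O)[C@H]3CC(O[Si](C)(C)C(C)(C)C)C=C | intermediate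
18 | tricyclic β-keto allyl ester | O=C1C=C[C@]23OC(=O)[C@@]1(C)[C@H]2[C@H](C(=O)OCC=C)C(=O)[C@H]3CC(O[Si](C)(C)C(C)(C)C)C=C | intermediate
19 | tertiary homopropargylic alcohol at C8 (both epimers) | O=C1C=C[C@]23OC(=O)[C@@]1(C)[C@H]2[C@H](C(=O)OCC=C)C(O)(CC#C)[C@H]3CC(O[Si](C)(C)C(C)(C)C)C=C | intermediate
20 | C8, C12 diol | O=C1C=C[C@]23OC(=O)[C@@]1(C)[C@H]2[C@H](C(=O)OCC=C)C(O)(CC#C)[C@H]3CC(O)C=C | intermediate
21 | vinyl ketone tertiary alcohol | O=C1C=C[C@]23OC(=O)[C@@]1(C)[C@H]2[C@H](C(=O)OCC=C)C(O)(CC#C)[C@H]3CC(=O)C=C | intermediate
22 | tert-alkyl chlorooxalate (not isolated) | O=C1C=C[C@]23OC(=O)[C@@]1(C)[C@H]2[C@H](C(=O)OCC=C)C(OC(=O)C(Cl)=O)(CC#C)[C@H]3CC(=O)C=C | intermediate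
23 | tert-alkyl N-phthalimidoyl oxalate | O=C1C=C[C@]23OC(=O)[C@@]1(C)[C@H]2[C@H](C(=O)OCC=C)C(OC(=O)C(=O)ON4C(=O)c5ccccc5C4=O)(CC#C)[C@H]3CC(=O)C=C | intermediate
24 | allyl ester of the 3,12-dioxo-1,16-diene 19,10-lactone (rings A to D) | O=C1C=C[C@]23OC(=O)[C@@]1(C)[C@H]2[C@H](C(=O)OCC=C)[C@]12C[C@H](C(=C)C1)C(=O)C[C@H]23 | intermediate
25 | 12α-alcohol | O=C1C=C[C@]23OC(=O)[C@@]1(C)[C@H]2[C@H](C(=O)OCC=C)[C@]12C[C@H](C(=C)C1)[C@@H](O)C[C@H]23 | intermediate
26 | 1β,2β-epoxy-3-ketone | O=C1[C@H]2O[C@H]2[C@]23OC(=O)[C@@]1(C)[C@H]2[C@H](C(=O)OCC=C)[C@]12C[C@H](C(=C)C1)[C@@H](O)C[C@H]23 | intermediate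
27 | allyl ester of the target | O=C1C[C@@H](O)[C@]23OC(=O)[C@@]1(C)[C@H]2[C@H](C(=O)OCC=C)[C@]12C[C@H](C(=C)C1)[C@@H](O)C[C@H]23 | intermediate
28 | CNP0259985.1 | C=C1C[C@]23C[C@H]1[C@@H](O)C[C@H]2[C@]12OC(=O)[C@](C)(C(=O)C[C@H]1O)[C@H]2[C@@H]3C(=O)O | target

## Step count and risks

Total steps: 19. Longest linear sequence: 16 steps (1, 3 to 5, 8 to 19).

Steps most likely to fail:

1. Step 15 (Proposed new method). The C13 α-keto radical may take a hydrogen atom before it closes onto the alkyne, or the cascade may stall after the first ring. The fallback makes the two bonds one after the other with known reactions and sets out from 23. It is run under the same photoredox conditions at 0.1 M with the Hantzsch ester added in one portion, a plain intramolecular Giese cyclization, to give tetracyclic ketone F1 (ring C closed, C8 quaternary with the propargyl arm β, C12 ketone). TBSOTf and Et3N convert it to its silyl enol ethers, of which the Δ12(13) isomer, silyl enol ether F2, is used; the Δ11 isomer cannot reach the alkyne and is hydrolysed back to the ketone with dilute acid. Ph3PAuCl and AgBF4 in CH2Cl2/MeOH then close ring D by 5-exo-dig attack of the enol ether on the alkyne activated by monovalent gold (Conia-ene type). The route is rejoined at 24.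

2. Step 8. Proton transfer from C5–H of the enedione to the basic lithium enolate, conjugate addition to the enedione, or poor facial control at C9 and C10 may erode the aldol. The fallback replaces the basic enolate by a Reformatsky reagent and sets out from 11. Deprotonation with LiN(i-Pr)2 and bromination with N-bromosuccinimide give α-bromo ester F3; activated Zn in THF gives Reformatsky reagent F4, which is cannulated off the excess metal and added to 8. The weakly basic zinc enolate adds 1,2 to C10 through a chair transition state to give zinc aldolate F5, which lactonizes on warming. The route is rejoined at 14.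

3. Step 9. Deprotonation at C9 followed by β-elimination of the C10 carboxylate (opening of the lactone) may compete with deprotonation at C6. The fallback changes the order of events: it sets out from 8 and 11 as in step 8, but the aldolate 13 is held at –78 °C before it lactonizes and LiN(SiMe3)2 is added. In 13 the C10 oxygen is an alkoxide, which is no leaving group and disfavors deprotonation at the neighboring C9, so the C6 enolate closes ring B first and gives dilithio alkoxide enolate F6. Warming then lets the C10 alkoxide close the lactone onto C19 to give enolate 16, which is quenched with AcOH. The route is rejoined at 17.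

Further compounds
F1 | step 15 | tetracyclic ketone (ring C closed; 8β-propargyl; 12-oxo; ring A enone lactone; allyl ester) | O=C1C=C[C@]23OC(=O)[C@@]1(C)[C@H]2[C@H](C(=O)OCC=C)[C@@]2(CC#C)CCC(=O)C[C@H]23
F2 | step 15 | Δ12(13) tert-butyldimethylsilyl enol ether of the tetracyclic ketone | O=C1C=C[C@]23OC(=O)[C@@]1(C)[C@H]2[C@H](C(=O)OCC=C)[C@@]2(CC#C)CC=C(O[Si](C)(C)C(C)(C)C)C[C@H]23
F3 | step 8 | methyl 2-bromo-4-[(tert-butyldimethylsilyl)oxy]hex-5-enoate | COC(=O)C(Br)CC(O[Si](C)(C)C(C)(C)C)C=C
F4 | step 8 | bromozinc enolate of the silyloxy ester (Reformatsky reagent) | COC(O[Zn]Br)=CCC(O[Si](C)(C)C(C)(C)C)C=C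
F5 | step 8 | bromozinc C10 aldolate | O=C1C=C[C@@](O[Zn]Br)([C@@H](C(=O)OC)CC(O[Si](C)(C)C(C)(C)C)C=C)[C@H](CC(=O)OC(C)(C)C)[C@]1(C)C(=O)OC
F6 | step 9 | dilithio C10 alkoxide and ring B β-keto ester enolate (lactone not yet closed) | O=C1C=C[C@@]2(O[Li])[C@H](CC(O[Si](C)(C)C(C)(C)C)C=C)C(O[Li])=C(C(=O)OC(C)(C)C)[C@@H]2[C@]1(C)C(=O)OC
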